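The O1–C8a aryl ether bond of the pyran ring is formed last. C8a lies ortho to the C8 ketone and meta to the C5 and C7 phenols, so it is the only arene carbon that ordinary electrophilic substitution of the acylated 2-methylresorcinol core cannot oxygenate. A ketone-guided palladium C–H etherification brings the third ring oxygen there and closes the pyran in one operation from a tethered tertiary alcohol. The precursor is an open-chain, (R)-configured, silyl-protected benzylic carbinol bearing that tertiary alcohol, on a 3-phenylpropanoyl resorcinol whose phenols are masked as pivalates, which resist shifting to the neighbouring benzylic oxygen. C4 is set earlier by catalytic asymmetric methallylboration.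

Key step: step 7

Remark on the chemistry: the (R)-configured phosphoric acid is assumed to deliver the methallyl group to the Re face of the aldehyde, as it does with simple aryl aldehydes; if a configuration check on the adduct shows the opposite sense, the (S)-catalyst is used.

Step 1
Reactants: 1 2-methylresorcinol (2-methylbenzene-1,3-diol); 2 3-phenylpropanoic acid
Product: 3 1-(2,4-dihydroxy-3-methylphenyl)-3-phenylpropan-1-one
Conditions: BF3·OEt2 (as solvent), 90 °C; then H2O
Reagents that add atoms: none
Why: Friedel–Crafts acylation of the resorcinol by the free acid in BF3·OEt2 (Nencki type) should stop at the mono-ketone, because the two candidate ring positions are equivalent and the product, chelated through its ortho hydroxyl, is deactivated towards a second acylation.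

Step 2
Reactants: 3 1-(2,4-dihydroxy-3-methylphenyl)-3-phenylpropan-1-one
Product: 4 2,4-dihydroxy-3-methyl-5-(3-phenylpropanoyl)benzaldehyde
Conditions: hexamethylenetetramine, CF3CO2H, 80 °C; then 2 M HCl, 60 °C
Reagents that add atoms: hexamethylenetetramine (C1N2CN3CN1CN(C2)C3); water (O)
Why: The Duff reaction should formylate the only carbon that is still activated (ortho to the 4-hydroxyl, para to the 2-hydroxyl), whereas the usual Vilsmeier reagent is avoided because it condenses at the CH2 next to an ortho-hydroxyaryl ketone and would build a chromone.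

Step 3
Reactants: 4 2,4-dihydroxy-3-methyl-5-(3-phenylpropanoyl)benzaldehyde
Product: 5 4-formyl-2-methyl-6-(3-phenylpropanoyl)-1,3-phenylene bis(2,2-dimethylpropanoate)
Conditions: t-BuCOCl, Et3N, 4-(dimethylamino)pyridine (cat.), CH2Cl2, 0 °C to rt
Reagents that add atoms: pivaloyl chloride (CC(C)(C)C(=O)Cl)
Why: Nucleophile-catalysed acylation with an acid chloride esterifies even the two hydrogen-bonded phenols, and pivalates are chosen over smaller acyl groups because they should not migrate to the benzylic hydroxyl made in step 4 and are inert to the oxidant of step 7.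

Step 4
Reactants: 5 4-formyl-2-methyl-6-(3-phenylpropanoyl)-1,3-phenylene bis(2,2-dimethylpropanoate); 6 2-methylallylboronic acid pinacol ester
Product: 8 4-[(1R)-1-hydroxy-3-methylbut-3-en-1-yl]-2-methyl-6-(3-phenylpropanoyl)-1,3-phenylene bis(2,2-dimethylpropanoate), via pinacol borate ester 7 (not isolated)
Conditions: (R)-3,3'-bis(2,4,6-triisopropylphenyl)-1,1'-binaphthyl-2,2'-diyl hydrogen phosphate (5 mol%), toluene, −30 °C; then pH 7 buffer, rt
Reagents that add atoms: none
Why: Chiral phosphoric acid catalysed allylboration passes through a closed six-membered chair transition state in which the catalyst hydrogen-bonds the boronate oxygen and the formyl hydrogen, so the methallyl group should add to the Re face and set C4 as R, the ketone and the esters being far less electrophilic than the aldehyde.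

Step 5
Reactants: 8 4-[(1R)-1-hydroxy-3-methylbut-3-en-1-yl]-2-methyl-6-(3-phenylpropanoyl)-1,3-phenylene bis(2,2-dimethylpropanoate)
Product: 9 4-[(1R)-1-(tert-butyldimethylsilyloxy)-3-methylbut-3-en-1-yl]-2-methyl-6-(3-phenylpropanoyl)-1,3-phenylene bis(2,2-dimethylpropanoate)
Conditions: TBSOTf, 2,6-lutidine, CH2Cl2, −78 °C
Reagents that add atoms: tert-butyldimethylsilyl trifluoromethanesulfonate (CC(C)(C)[Si](C)(C)OS(=O)(=O)C(F)(F)F)
Why: Silylation of the secondary alcohol with a silyl triflate and a hindered pyridine base is fast at −78 °C, which should leave the enolisable ketone and the aryl esters untouched and cannot affect C4 because its C–O bond stays intact.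

Step 6
Reactants: 9 4-[(1R)-1-(tert-butyldimethylsilyloxy)-3-methylbut-3-en-1-yl]-2-methyl-6-(3-phenylpropanoyl)-1,3-phenylene bis(2,2-dimethylpropanoate)
Product: 11 4-[(1R)-1-(tert-butyldimethylsilyloxy)-3-hydroxy-3-methylbutyl]-2-methyl-6-(3-phenylpropanoyl)-1,3-phenylene bis(2,2-dimethylpropanoate), via tertiary hydroperoxide 10 (not isolated)
Conditions: Mn(dpm)3 (dpm = 2,2,6,6-tetramethylheptane-3,5-dionate; 10 mol%), PhSiH3, O2 (1 atm), i-PrOH/CH2Cl2, 0 °C to rt; then PPh3
Reagents that add atoms: dioxygen (O=O)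
Why: Mukaiyama hydration (hydrogen-atom transfer from a manganese hydride to the 1,1-disubstituted alkene, capture of the tertiary radical by O2, reduction of the hydroperoxide) should give the Markovnikov tertiary alcohol under neutral conditions that spare ketone, esters and silyl ether.

Step 7
Reactants: 11 4-[(1R)-1-(tert-butyldimethylsilyloxy)-3-hydroxy-3-methylbutyl]-2-methyl-6-(3-phenylpropanoyl)-1,3-phenylene bis(2,2-dimethylpropanoate)
Product: 12 (4R)-4-(tert-butyldimethylsilyloxy)-2,2,6-trimethyl-8-(3-phenylpropanoyl)chromane-5,7-diyl bis(2,2-dimethylpropanoate)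
Conditions: Pd(OAc)2 (10 mol%), PhI(OAc)2 (1.5 equiv), Li2CO3 (1.5 equiv), C6F6, 100 °C (sealed tube)
Reagents that add atoms: none
Why: Proposed new method: the ketone oxygen, helped by the tertiary alkoxide as a second donor arm, should hold divalent palladium over the one C–H that lies between them, which is cleaved by carboxylate-assisted concerted metalation–deprotonation; PhI(OAc)2 then oxidises the aryl palladium species to tetravalent palladium, and C(aryl)–O reductive elimination with the bound alkoxide forms O1–C8a and returns divalent palladium. The closest known reaction types are the Pd(OAc)2/PhI(OAc)2 hydroxyl-directed C–H activation/C–O cyclisation of tertiary alcohols to dihydrobenzofurans and the ketone-directed ortho C–H oxygenation of aryl ketones, which are merged here and extended to a ring one atom larger. The pyran ring closes by reductive elimination from a seven-membered aryl(alkoxo)palladacycle, a metal-templated six-membered closure at an aryl carbon and not an ionic cyclisation. No stereocentre is formed, and C4 stays R because neither its C–H nor its C–O bond takes part. Site selectivity needs no control beyond the substrate, since this is the only C–H ortho to the ketone and the only one ortho to the carbinol arm, while alkoxide must beat acetate in the reductive elimination, which intramolecular delivery, the gem-dimethyl group, the carbonate base and the non-coordinating solvent are meant to secure. The pivalates and the silyl ether keep the phenols and the secondary carbinol from the oxidant, and the tertiary alcohol has no carbinol hydrogen for palladium to abstract.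

Step 8
Reactants: 12 (4R)-4-(tert-butyldimethylsilyloxy)-2,2,6-trimethyl-8-(3-phenylpropanoyl)chromane-5,7-diyl bis(2,2-dimethylpropanoate)
Product: 14 1-[(4R)-4,5,7-trihydroxy-2,2,6-trimethylchroman-8-yl]-3-phenylpropan-1-one, via silyl ether diphenol 13 (not isolated)
Conditions: K2CO3, MeOH, rt; then AcOH to neutrality, evaporation; Bu4NF/AcOH (1:1), THF, 0 °C to rt
Reagents that add atoms: none
Why: Methanolysis of the two aryl pivalates, whose phenoxide leaving groups are stabilised by the ortho or para ketone, is run first so that no acyl group can move to the C4 oxygen, and buffered fluoride desilylation then frees the acid-sensitive benzylic alcohol without acid, neither operation breaking a bond at C4.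

Compound list
1 | 2-methylresorcinol (2-methylbenzene-1,3-diol) | Cc1c(O)cccc1O | starting material
2 | 3-phenylpropanoic acid | OC(=O)CCc1ccccc1 | starting material
3 | 1-(2,4-dihydroxy-3-methylphenyl)-3-phenylpropan-1-one | Cc1c(O)ccc(C(=O)CCc2ccccc2)c1O | intermediate
4 | 2,4-dihydroxy-3-methyl-5-(3-phenylpropanoyl)benzaldehyde | Cc1c(O)c(C=O)cc(C(=O)CCc2ccccc2)c1O | intermediate
5 | 4-formyl-2-methyl-6-(3-phenylpropanoyl)-1,3-phenylene bis(2,2-dimethylpropanoate) | Cc1c(OC(=O)C(C)(C)C)c(C(=O)CCc2ccccc2)cc(C=O)c1OC(=O)C(C)(C)C | intermediate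
6 | 2-methylallylboronic acid pinacol ester (4,4,5,5-tetramethyl-2-(2-methylprop-2-en-1-yl)-1,3,2-dioxaborolane) | CC(=C)CB1OC(C)(C)C(C)(C)O1 | starting material
7 | 2-methyl-4-{(1R)-3-methyl-1-[(4,4,5,5-tetramethyl-1,3,2-dioxaborolan-2-yl)oxy]but-3-en-1-yl}-6-(3-phenylpropanoyl)-1,3-phenylene bis(2,2-dimethylpropanoate) | Cc1c(OC(=O)C(C)(C)C)c(C(=O)CCc2ccccc2)cc(c1OC(=O)C(C)(C)C)[C@H](OB1OC(C)(C)C(C)(C)O1)CC(C)=C | intermediate (not isolated)
8 | 4-[(1R)-1-hydroxy-3-methylbut-3-en-1-yl]-2-methyl-6-(3-phenylpropanoyl)-1,3-phenylene bis(2,2-dimethylpropanoate) | Cc1c(OC(=O)C(C)(C)C)c(C(=O)CCc2ccccc2)cc(c1OC(=O)C(C)(C)C)[C@H](O)CC(C)=C | intermediate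
9 | 4-[(1R)-1-(tert-butyldimethylsilyloxy)-3-methylbut-3-en-1-yl]-2-methyl-6-(3-phenylpropanoyl)-1,3-phenylene bis(2,2-dimethylpropanoate) | Cc1c(OC(=O)C(C)(C)C)c(C(=O)CCc2ccccc2)cc(c1OC(=O)C(C)(C)C)[C@H](O[Si](C)(C)C(C)(C)C)CC(C)=C | intermediate
10 | 4-[(1R)-1-(tert-butyldimethylsilyloxy)-3-hydroperoxy-3-methylbutyl]-2-methyl-6-(3-phenylpropanoyl)-1,3-phenylene bis(2,2-dimethylpropanoate) | Cc1c(OC(=O)C(C)(C)C)c(C(=O)CCc2ccccc2)cc(c1OC(=O)C(C)(C)C)[C@H](O[Si](C)(C)C(C)(C)C)CC(C)(C)OO | intermediate (not isolated)
11 | 4-[(1R)-1-(tert-butyldimethylsilyloxy)-3-hydroxy-3-methylbutyl]-2-methyl-6-(3-phenylpropanoyl)-1,3-phenylene bis(2,2-dimethylpropanoate) | Cc1c(OC(=O)C(C)(C)C)c(C(=O)CCc2ccccc2)cc(c1OC(=O)C(C)(C)C)[C@H](O[Si](C)(C)C(C)(C)C)CC(C)(C)O | intermediate (precursor of the key step)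
12 | (4R)-4-(tert-butyldimethylsilyloxy)-2,2,6-trimethyl-8-(3-phenylpropanoyl)chromane-5,7-diyl bis(2,2-dimethylpropanoate) | Cc1c(OC(=O)C(C)(C)C)c(C(=O)CCc2ccccc2)c2c(c1OC(=O)C(C)(C)C)[C@H](O[Si](C)(C)C(C)(C)C)CC(C)(C)O2 | intermediate (product of the key step)
13 | 1-[(4R)-4-(tert-butyldimethylsilyloxy)-5,7-dihydroxy-2,2,6-trimethylchroman-8-yl]-3-phenylpropan-1-one | Cc1c(O)c(C(=O)CCc2ccccc2)c2c(c1O)[C@H](O[Si](C)(C)C(C)(C)C)CC(C)(C)O2 | intermediate (not isolated)
14 | 1-[(4R)-4,5,7-trihydroxy-2,2,6-trimethylchroman-8-yl]-3-phenylpropan-1-one | Cc1c(O)c(C(=O)CCc2ccccc2)c2c(c1O)[C@H](O)CC(C)(C)O2 | target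

Total step count: 8. Longest linear sequence: 8 steps, from 1 to 14.

Steps most likely to fail

Step 7. Palladium may not reach the C–H flanked by the acyl group and the branched carbinol arm. The tetravalent palladium intermediate may also release an aryl acetate, or the saturated ketone may be dehydrogenated to the chalcone, before the alkoxide couples. The fallback makes the same O1–C8a bond by known aryl halide chemistry; it sets out from 1 and comes back at 12.
- Pivaloylation of 1 (t-BuCOCl, Et3N, 4-(dimethylamino)pyridine, CH2Cl2) gives 2-methyl-1,3-phenylene bis(2,2-dimethylpropanoate) F1.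
- Sterically governed iridium-catalysed C–H borylation ([Ir(OMe)(cod)]2, 4,4'-di-tert-butyl-2,2'-bipyridine, B2pin2, THF, 80 °C) takes place at C5, the only C–H without an ortho neighbour, and gives the aryl pinacol boronate F2.
- CuBr2 in MeOH/H2O (80 °C, same flask) turns it into 5-bromo-2-methyl-1,3-phenylene bis(2,2-dimethylpropanoate) F3, and K2CO3 in MeOH frees 5-bromo-2-methylbenzene-1,3-diol F4.
- The conditions of steps 1 to 6 are then applied in the same order. Acylation with 2 gives the bromo ketone F5, Duff formylation the bromo aldehyde F6, and pivaloylation the bromo aldehyde bis-pivalate F7. Methallylboration with 6 gives the pinacol borate F8 and, after buffer, the (R)-homoallylic alcohol F9. Silylation gives the silyl ether F10, and Mukaiyama hydration gives the hydroperoxide F11 and, after PPh3, the bromo tertiary alcohol F12.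
- Palladium-catalysed intramolecular etherification of the aryl bromide (Pd(OAc)2, 2-(di-tert-butylphosphino)-1,1'-binaphthyl, Cs2CO3, toluene, 80 °C) then gives 12. It runs by oxidative addition to zerovalent palladium, alkoxide exchange and C–O reductive elimination, and tertiary alcohols suit it because their alkoxides lack a hydrogen on the carbinol carbon.

Step 4. Facial selectivity may be poor because the ortho pivalate and the ketone compete for the hydrogen bonds of the catalyst, or an uncatalysed background addition to the electron-poor aldehyde may erode it. The fallback is a Keck asymmetric methallylation, which replaces the Brønsted acid and boronate by a chiral titanium Lewis acid and an allylstannane reacting through an open transition state. It sets out from 5 and comes back at 8: methallyltributylstannane, (R)-1,1'-bi-2-naphthol and Ti(OiPr)4 (10 mol% each; the ligand enantiomer that gives Re-face addition), 4 Å molecular sieves, CH2Cl2, −20 °C. The tributylstannyl ether F13 first formed is hydrolysed to 8 on work-up.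

Step 2. The aminomethyl intermediates of the Duff reaction may bridge two arenes through a methylene group, or the iminium may attack the enolisable ketone in a Mannich reaction. The fallback is a Rieche formylation, in which no amine is involved and the titanium phenoxide of the 4-hydroxyl delivers the electrophile to its own ortho carbon. It sets out from 3 and comes back at 4: Cl2CHOMe, TiCl4, CH2Cl2, 0 °C. The aryl(chloro)methyl methyl ether F14 is hydrolysed to 4 by aqueous HCl.

Further compounds
F1 | step 7 | 2-methyl-1,3-phenylene bis(2,2-dimethylpropanoate) | Cc1c(OC(=O)C(C)(C)C)cccc1OC(=O)C(C)(C)C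
F2 | step 7 | 2-methyl-5-(4,4,5,5-tetramethyl-1,3,2-dioxaborolan-2-yl)-1,3-phenylene bis(2,2-dimethylpropanoate) | Cc1c(OC(=O)C(C)(C)C)cc(B2OC(C)(C)C(C)(C)O2)cc1OC(=O)C(C)(C)C
F3 | step 7 | 5-bromo-2-methyl-1,3-phenylene bis(2,2-dimethylpropanoate) | Cc1c(OC(=O)C(C)(C)C)cc(Br)cc1OC(=O)C(C)(C)C
F4 | step 7 | 5-bromo-2-methylbenzene-1,3-diol | Cc1c(O)cc(Br)cc1O
F5 | step 7 | 1-(6-bromo-2,4-dihydroxy-3-methylphenyl)-3-phenylpropan-1-one | Cc1c(O)cc(Br)c(C(=O)CCc2ccccc2)c1O
F6 | step 7 | 2-bromo-4,6-dihydroxy-5-methyl-3-(3-phenylpropanoyl)benzaldehyde | Cc1c(O)c(C=O)c(Br)c(C(=O)CCc2ccccc2)c1O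
F7 | step 7 | 5-bromo-4-formyl-2-methyl-6-(3-phenylpropanoyl)-1,3-phenylene bis(2,2-dimethylpropanoate) | Cc1c(OC(=O)C(C)(C)C)c(C(=O)CCc2ccccc2)c(Br)c(C=O)c1OC(=O)C(C)(C)C
F8 | step 7 | 5-bromo-2-methyl-4-{(1R)-3-methyl-1-[(4,4,5,5-tetramethyl-1,3,2-dioxaborolan-2-yl)oxy]but-3-en-1-yl}-6-(3-phenylpropanoyl)-1,3-phenylene bis(2,2-dimethylpropanoate) | Cc1c(OC(=O)C(C)(C)C)c(C(=O)CCc2ccccc2)c(Br)c(c1OC(=O)C(C)(C)C)[C@H](OB1OC(C)(C)C(C)(C)O1)CC(C)=C
F9 | step 7 | 5-bromo-4-[(1R)-1-hydroxy-3-methylbut-3-en-1-yl]-2-methyl-6-(3-phenylpropanoyl)-1,3-phenylene bis(2,2-dimethylpropanoate) | Cc1c(OC(=O)C(C)(C)C)c(C(=O)CCc2ccccc2)c(Br)c(c1OC(=O)C(C)(C)C)[C@H](O)CC(C)=C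
F10 | step 7 | 5-bromo-4-[(1R)-1-(tert-butyldimethylsilyloxy)-3-methylbut-3-en-1-yl]-2-methyl-6-(3-phenylpropanoyl)-1,3-phenylene bis(2,2-dimethylpropanoate) | Cc1c(OC(=O)C(C)(C)C)c(C(=O)CCc2ccccc2)c(Br)c(c1OC(=O)C(C)(C)C)[C@H](O[Si](C)(C)C(C)(C)C)CC(C)=C
F11 | step 7 | 5-bromo-4-[(1R)-1-(tert-butyldimethylsilyloxy)-3-hydroperoxy-3-methylbutyl]-2-methyl-6-(3-phenylpropanoyl)-1,3-phenylene bis(2,2-dimethylpropanoate) | Cc1c(OC(=O)C(C)(C)C)c(C(=O)CCc2ccccc2)c(Br)c(c1OC(=O)C(C)(C)C)[C@H](O[Si](C)(C)C(C)(C)C)CC(C)(C)OO
F12 | step 7 | 5-bromo-4-[(1R)-1-(tert-butyldimethylsilyloxy)-3-hydroxy-3-methylbutyl]-2-methyl-6-(3-phenylpropanoyl)-1,3-phenylene bis(2,2-dimethylpropanoate) | Cc1c(OC(=O)C(C)(C)C)c(C(=O)CCc2ccccc2)c(Br)c(c1OC(=O)C(C)(C)C)[C@H](O[Si](C)(C)C(C)(C)C)CC(C)(C)O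
F13 | step 4 | 2-methyl-4-{(1R)-3-methyl-1-[(tributylstannyl)oxy]but-3-en-1-yl}-6-(3-phenylpropanoyl)-1,3-phenylene bis(2,2-dimethylpropanoate) | Cc1c(OC(=O)C(C)(C)C)c(C(=O)CCc2ccccc2)cc(c1OC(=O)C(C)(C)C)[C@H](O[Sn](CCCC)(CCCC)CCCC)CC(C)=C
F14 | step 2 | 1-{5-[chloro(methoxy)methyl]-2,4-dihydroxy-3-methylphenyl}-3-phenylpropan-1-one | COC(Cl)c1cc(C(=O)CCc2ccccc2)c(O)c(C)c1O
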